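**Retrosynthetic overview**

- The target is read as the (2R,3R), 2,3-cis flavan. It comes from ten-fold O-debenzylation of a deca-O-benzyl bis-gallate, made by double esterification of 5,7,3',5'-tetra-O-benzyl-epigallocatechin (free 3-OH and 4'-OH; the 4'-O is carried as an allyl ether) with 3,4,5-tris(benzyloxy)benzoic acid.
- The cis-flavan-3-ol comes from a (2R)-flavan-3-one (hydride anti to the C2 aryl), and that from reductive Nef reaction of a (2R)-2-aryl-3-nitro-2H-chromene, whose nitro-bearing carbon is the masked C3 carbonyl.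
- Key disconnection C3–C4 (with O1–C2): an enantioselective oxa-Michael/Henry cascade of a ring A salicylaldehyde with a ring B nitrostyrene. The nitronate carbon, an acyl-anion equivalent, attacks the aldehyde carbon, so two carbonyl-type carbons are joined, and C2 is set in the same step.
- C2–C3: the nitrostyrene comes from the ring B aldehyde and nitromethane (Henry condensation), so nitromethane stitches two aldehyde carbons as a carbonyl 1,1-dianion equivalent.
- Ring order: rings A and B are bought as 2,4,6- and 3,4,5-trihydroxybenzaldehyde; ring C (the pyran) is the only ring formed, in the key step; the two galloyl rings are attached last.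

Assumption: the pyrrolidine antipode named in step 4 is taken to give the (2R)-nitrochromene; if the first run shows the other sense, its mirror image (from D-proline) is used and nothing else changes.

**Route**

Step 1
Reactants: 1 3,4,5-trihydroxybenzaldehyde
Product: 3 3,5-bis(benzyloxy)-4-(prop-2-en-1-yloxy)benzaldehyde, via 4-O-allyl aldehyde 2 (not isolated)
Conditions: allyl bromide (1.0 equiv), NaHCO3, DMF, 40 °C, argon; then BnBr (2.4 equiv), K2CO3, 60 °C
Reagents that add atoms: allyl bromide, C=CCBr; benzyl bromide, BrCc1ccccc1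
Why: Regioselective Williamson etherification, in which the 4-OH (para to the formyl group) is the most acidic so NaHCO3 ionises and allylates only O4, after which K2CO3/BnBr benzylates the two remaining phenols in the same flask.

Step 2
Reactants: 3 3,5-bis(benzyloxy)-4-(prop-2-en-1-yloxy)benzaldehyde; 4 nitromethane
Product: 5 1,3-bis(benzyloxy)-5-[(E)-2-nitroethenyl]-2-(prop-2-en-1-yloxy)benzene
Conditions: MeNO2 (5 equiv), NH4OAc (0.5 equiv), AcOH, 100 °C
Reagents that add atoms: none
Why: Henry (nitroaldol) condensation with dehydration gives the conjugated E-nitroalkene and forms the C2–C3 bond, the nitromethane carbon (future C3) reacting as a nucleophile although it ends as a carbinol carbon.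

Step 3
Reactants: 6 2,4,6-trihydroxybenzaldehyde
Product: 7 2,4-bis(benzyloxy)-6-hydroxybenzaldehyde
Conditions: BnBr (2.05 equiv), K2CO3, DMF, rt
Reagents that add atoms: benzyl bromide, BrCc1ccccc1
Why: Williamson etherification that stops at the dibenzyl ether because the last ortho hydroxyl is held in a hydrogen bond to the formyl group (the same selectivity as with 2,4,6-trihydroxyacetophenone).

Step 4
Reactants: 7 2,4-bis(benzyloxy)-6-hydroxybenzaldehyde; 5 1,3-bis(benzyloxy)-5-[(E)-2-nitroethenyl]-2-(prop-2-en-1-yloxy)benzene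
Product: 9 (2R)-5,7-bis(benzyloxy)-2-[3,5-bis(benzyloxy)-4-(prop-2-en-1-yloxy)phenyl]-3-nitro-2H-chromene, via oxa-Michael adduct 8 (not isolated)
Conditions: (S)-2-{[(1-methyl-1H-imidazol-2-yl)sulfanyl]methyl}pyrrolidine (20 mol%), salicylic acid (20 mol%), DMSO, rt; recrystallisation
Reagents that add atoms: none
Why: Enantioselective oxa-Michael/Henry cascade under aromatic iminium catalysis, in which the chiral pyrrolidine condenses with the aldehyde of 7, the phenol oxygen adds to one enantioface of nitroalkene 5 (this sets C2 as R), and the resulting nitronate, a masked acyl anion for the later C3 carbonyl, closes ring C on the iminium carbon (C3–C4 bond) before the amine is expelled to leave the nitroalkene; the precedent is the amine/salicylic acid-catalysed synthesis of 2-aryl-3-nitro-2H-chromenes from salicylaldehydes and nitrostyrenes, and recrystallisation of the product raises the ee.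

Step 5
Reactants: 9 (2R)-5,7-bis(benzyloxy)-2-[3,5-bis(benzyloxy)-4-(prop-2-en-1-yloxy)phenyl]-3-nitro-2H-chromene
Product: 12 (2R)-5,7-bis(benzyloxy)-2-[3,5-bis(benzyloxy)-4-(prop-2-en-1-yloxy)phenyl]chroman-3-one, via oxime 10 (not isolated), via imine 11 (not isolated)
Conditions: Fe powder (6 equiv), AcOH/H2O 5:1, 60 °C, argon; crude ketone used at once
Reagents that add atoms: water, O
Why: Reductive Nef reaction, in which iron in acetic acid reduces the conjugated nitroalkene to the oxime and on to the imine, which the aqueous acid hydrolyses to the C3 ketone, so the nitro-bearing carbon is unmasked as a carbonyl while C2 is not a reacting centre.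

Step 6
Reactants: 12 (2R)-5,7-bis(benzyloxy)-2-[3,5-bis(benzyloxy)-4-(prop-2-en-1-yloxy)phenyl]chroman-3-one
Product: 13 (2R,3R)-5,7-bis(benzyloxy)-2-[3,5-bis(benzyloxy)-4-(prop-2-en-1-yloxy)phenyl]chroman-3-ol (2,3-cis)
Conditions: LiBH(s-Bu)3 (1.5 equiv), THF, −78 °C; then H2O
Reagents that add atoms: none
Why: Substrate-controlled ketone reduction in which the bulky LiBH(s-Bu)3 delivers hydride to the carbonyl face opposite the C2 aryl group, so the new hydroxyl is cis to the aryl (3R), as in the known reductions of benzylated flavan-3-ones to the epi series.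

Step 7
Reactants: 13 (2R,3R)-5,7-bis(benzyloxy)-2-[3,5-bis(benzyloxy)-4-(prop-2-en-1-yloxy)phenyl]chroman-3-ol
Product: 14 (2R,3R)-5,7-bis(benzyloxy)-2-[3,5-bis(benzyloxy)-4-hydroxyphenyl]chroman-3-ol
Conditions: Pd(PPh3)4 (5 mol%), morpholine (5 equiv), THF, rt
Reagents that add atoms: none
Why: Tsuji–Trost deallylation, in which zerovalent palladium ionises the aryl allyl ether to a π-allyl complex that morpholine captures, freeing only the 4'-phenol while the benzyl ethers and the secondary alcohol are untouched.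

Step 8
Reactants: 14 (2R,3R)-5,7-bis(benzyloxy)-2-[3,5-bis(benzyloxy)-4-hydroxyphenyl]chroman-3-ol; 15 3,4,5-tris(benzyloxy)benzoic acid
Product: 16 (2R,3R)-5,7-bis(benzyloxy)-2-{3,5-bis(benzyloxy)-4-[3,4,5-tris(benzyloxy)benzoyloxy]phenyl}chroman-3-yl 3,4,5-tris(benzyloxy)benzoate
Conditions: 15 (2.6 equiv), DCC (3 equiv), 4-(dimethylamino)pyridine (0.4 equiv), CH2Cl2, rt
Reagents that add atoms: none
Why: Steglich esterification (carbodiimide activation, acyl transfer through the N-acylpyridinium ion) acylates both the axial 3-OH and the hindered 4'-phenol without touching a stereocentre.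

Step 9
Reactants: 16 (2R,3R)-5,7-bis(benzyloxy)-2-{3,5-bis(benzyloxy)-4-[3,4,5-tris(benzyloxy)benzoyloxy]phenyl}chroman-3-yl 3,4,5-tris(benzyloxy)benzoate
Product: 17 (2R,3R)-5,7-dihydroxy-2-[3,5-dihydroxy-4-(3,4,5-trihydroxybenzoyloxy)phenyl]chroman-3-yl 3,4,5-trihydroxybenzoate (epigallocatechin 3,4'-di-O-gallate)
Conditions: H2 (1 atm), Pd(OH)2/C, THF/MeOH 4:1, rt
Reagents that add atoms: none
Why: Catalytic hydrogenolysis of the ten benzyl ethers under neutral conditions leaves the two gallate esters and the benzylic C2–O1 bond intact, as in the last step of benzyl-based gallocatechin gallate syntheses.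

**Compound list**

1 | 3,4,5-trihydroxybenzaldehyde | O=Cc1cc(O)c(O)c(O)c1 | starting material
2 | 3,5-dihydroxy-4-(prop-2-en-1-yloxy)benzaldehyde (4-O-allyl aldehyde, not isolated) | O=Cc1cc(O)c(OCC=C)c(O)c1 | intermediate
3 | 3,5-bis(benzyloxy)-4-(prop-2-en-1-yloxy)benzaldehyde | O=Cc1cc(OCc2ccccc2)c(OCC=C)c(OCc2ccccc2)c1 | intermediate
4 | nitromethane | C[N+](=O)[O-] | starting material
5 | 1,3-bis(benzyloxy)-5-[(E)-2-nitroethenyl]-2-(prop-2-en-1-yloxy)benzene | [O-][N+](=O)/C=C/c1cc(OCc2ccccc2)c(OCC=C)c(OCc2ccccc2)c1 | intermediate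
6 | 2,4,6-trihydroxybenzaldehyde | O=Cc1c(O)cc(O)cc1O | starting material
7 | 2,4-bis(benzyloxy)-6-hydroxybenzaldehyde | O=Cc1c(O)cc(OCc2ccccc2)cc1OCc1ccccc1 | intermediate
8 | 2,4-bis(benzyloxy)-6-{(1R)-1-[3,5-bis(benzyloxy)-4-(prop-2-en-1-yloxy)phenyl]-2-nitroethoxy}benzaldehyde (oxa-Michael adduct, not isolated; drawn as the free aldehyde, in the flask it is bound to the amine catalyst as the iminium ion) | O=Cc1c(O[C@@H](C[N+](=O)[O-])c2cc(OCc3ccccc3)c(OCC=C)c(OCc3ccccc3)c2)cc(OCc2ccccc2)cc1OCc1ccccc1 | intermediate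
9 | (2R)-5,7-bis(benzyloxy)-2-[3,5-bis(benzyloxy)-4-(prop-2-en-1-yloxy)phenyl]-3-nitro-2H-chromene | [O-][N+](=O)C1=Cc2c(OCc3ccccc3)cc(OCc3ccccc3)cc2O[C@@H]1c1cc(OCc2ccccc2)c(OCC=C)c(OCc2ccccc2)c1 | intermediate
10 | (2R)-5,7-bis(benzyloxy)-2-[3,5-bis(benzyloxy)-4-(prop-2-en-1-yloxy)phenyl]chroman-3-one oxime (not isolated, oxime geometry not defined) | ON=C1Cc2c(OCc3ccccc3)cc(OCc3ccccc3)cc2O[C@@H]1c1cc(OCc2ccccc2)c(OCC=C)c(OCc2ccccc2)c1 | intermediate
11 | (2R)-5,7-bis(benzyloxy)-2-[3,5-bis(benzyloxy)-4-(prop-2-en-1-yloxy)phenyl]chroman-3-imine (not isolated) | N=C1Cc2c(OCc3ccccc3)cc(OCc3ccccc3)cc2O[C@@H]1c1cc(OCc2ccccc2)c(OCC=C)c(OCc2ccccc2)c1 | intermediate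
12 | (2R)-5,7-bis(benzyloxy)-2-[3,5-bis(benzyloxy)-4-(prop-2-en-1-yloxy)phenyl]chroman-3-one | O=C1Cc2c(OCc3ccccc3)cc(OCc3ccccc3)cc2O[C@@H]1c1cc(OCc2ccccc2)c(OCC=C)c(OCc2ccccc2)c1 | intermediate
13 | (2R,3R)-5,7-bis(benzyloxy)-2-[3,5-bis(benzyloxy)-4-(prop-2-en-1-yloxy)phenyl]chroman-3-ol (2,3-cis) | C=CCOc1c(OCc2ccccc2)cc([C@H]2Oc3cc(OCc4ccccc4)cc(OCc4ccccc4)c3C[C@H]2O)cc1OCc1ccccc1 | intermediate
14 | (2R,3R)-5,7-bis(benzyloxy)-2-[3,5-bis(benzyloxy)-4-hydroxyphenyl]chroman-3-ol | Oc1c(OCc2ccccc2)cc([C@H]2Oc3cc(OCc4ccccc4)cc(OCc4ccccc4)c3C[C@H]2O)cc1OCc1ccccc1 | intermediate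
15 | 3,4,5-tris(benzyloxy)benzoic acid | O=C(O)c1cc(OCc2ccccc2)c(OCc2ccccc2)c(OCc2ccccc2)c1 | starting material
16 | (2R,3R)-5,7-bis(benzyloxy)-2-{3,5-bis(benzyloxy)-4-[3,4,5-tris(benzyloxy)benzoyloxy]phenyl}chroman-3-yl 3,4,5-tris(benzyloxy)benzoate | O=C(Oc1c(OCc2ccccc2)cc([C@H]2Oc3cc(OCc4ccccc4)cc(OCc4ccccc4)c3C[C@H]2OC(=O)c2cc(OCc3ccccc3)c(OCc3ccccc3)c(OCc3ccccc3)c2)cc1OCc1ccccc1)c1cc(OCc2ccccc2)c(OCc2ccccc2)c(OCc2ccccc2)c1 | intermediate
17 | (2R,3R)-5,7-dihydroxy-2-[3,5-dihydroxy-4-(3,4,5-trihydroxybenzoyloxy)phenyl]chroman-3-yl 3,4,5-trihydroxybenzoate (epigallocatechin 3,4'-di-O-gallate) | O=C(Oc1c(O)cc([C@H]2Oc3cc(O)cc(O)c3C[C@H]2OC(=O)c2cc(O)c(O)c(O)c2)cc1O)c1cc(O)c(O)c(O)c1 | target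

**Step count and risks**

Total step count: 9. Longest linear sequence: 8 (steps 1, 2, 4, 5, 6, 7, 8, 9); step 3 is the only branch.

The step most likely to fail is step 4. Aldehyde 7 is very electron-rich and flanked by two ortho substituents, so iminium formation may be slow and the ee modest. The fallback sets out from 7 and 5 and uses non-covalent catalysis instead. With the quinine-derived squaramide 3-{[3,5-bis(trifluoromethyl)phenyl]amino}-4-{[(8α,9S)-6'-methoxycinchonan-9-yl]amino}cyclobut-3-ene-1,2-dione (or its quinidine-derived counterpart, whichever gives 2R) in toluene at 0 °C, the oxa-Michael/Henry sequence stops at the alcohol stage and gives (2R)-5,7-bis(benzyloxy)-2-[3,5-bis(benzyloxy)-4-(prop-2-en-1-yloxy)phenyl]-3-nitrochroman-4-ol F1. F1 is crystallised to raise the ee and then dehydrated with catalytic p-toluenesulfonic acid in toluene at 50 °C, which comes back to the route at 9.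

The second is step 5. In warm acid the imine or the ketone can enolise towards C2 and erode the ee, or the reduction can stall at the oxime. The fallback sets out from 9 and separates reduction from hydrolysis. SnCl2·2H2O in EtOAc at rt reduces the nitroalkene only as far as the oxime 10, which is isolated here. The oxime is then exchanged onto glyoxylic acid (aqueous glyoxylic acid, THF, rt), a redox-neutral transoximation near pH 3 that comes back to the route at 12. This way makes no compound beyond those already listed (F0).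

The third is step 1. The one-pot 4-O-allylation may give mixtures with 3-O- and di-O-allyl products. The fallback sets out from 1 and differentiates O4 by removal instead of by selective installation. Exhaustive benzylation (BnBr, K2CO3, DMF) gives 3,4,5-tris(benzyloxy)benzaldehyde F2. MgBr2·OEt2 in toluene/Et2O at reflux then cleaves only the central ether, which is twisted out of plane between its neighbours and para to the carbonyl (as in the trimethoxy-to-syringaldehyde case), to give 3,5-bis(benzyloxy)-4-hydroxybenzaldehyde F3. Allylation of F3 (allyl bromide, K2CO3, acetone) comes back to the route at 3.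

**Further compounds**

F1 | step 4 | (2R)-5,7-bis(benzyloxy)-2-[3,5-bis(benzyloxy)-4-(prop-2-en-1-yloxy)phenyl]-3-nitrochroman-4-ol (C3 and C4 as formed) | [O-][N+](=O)C1C(O)c2c(OCc3ccccc3)cc(OCc3ccccc3)cc2O[C@@H]1c1cc(OCc2ccccc2)c(OCC=C)c(OCc2ccccc2)c1
F0 | step 5 | none | none
F2 | step 1 | 3,4,5-tris(benzyloxy)benzaldehyde | O=Cc1cc(OCc2ccccc2)c(OCc2ccccc2)c(OCc2ccccc2)c1
F3 | step 1 | 3,5-bis(benzyloxy)-4-hydroxybenzaldehyde | O=Cc1cc(OCc2ccccc2)c(O)c(OCc2ccccc2)c1
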